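**Remark on the chemistry.** The target has no stereocentre. Ring A is numbered C1 (ether oxygen), C2 (OMe), C3 and C5 (Br); ring B is numbered C1' (ether oxygen), C2' (OH), C3' (H), C4' to C6' (Br). Boronic acid 4 is assumed to be a purchasable building block.

## Analysis of the target

Target 11 is a diaryl ether: two benzene rings joined through one oxygen, with no further ring and no stereocentre. Ring A is a 3,5-dibromo-2-methoxyphenyl group. Ring B is a phenol with the ether oxygen at C1', the hydroxyl at C2', hydrogen at C3' and bromine at C4', C5' and C6'. The five aryl bromides rule out catalytic hydrogenation, zerovalent palladium and organolithium reagents late in the route, and the one methyl ether has to survive while the hydroxyl at C2' is unmasked. On ring B the ether oxygen sits between the C2' oxygen and the C6' bromine, so making the aryl–oxygen bond on a finished ring B would mean coupling a doubly ortho-substituted, electron-poor phenol. The real difficulty is the pattern of ring B: the hydroxyl directs electrophiles to C3' and C5', yet C3' must remain hydrogen while the three carbons next to it carry bromine. The strategy rests on C3'. An amino group placed there occupies that carbon, sends bromine to C4' and C6', leaves C5' to the C2' oxygen, and can afterwards be exchanged for hydrogen.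

## Retrosynthetic reasoning

**11 from 10.** The O–CH2Ph bond at C2' is cut last. A benzyl ether keeps the C2' oxygen a strong para donor during bromination, survives buffered bromination, metal reduction and diazotisation, and is removed by a boron Lewis acid at low temperature. No hydrogenolysis is needed, and the methyl ether on ring A stays.

**10 from 8 (through 9).** The C3'–H bond is traced back to a C3'–N bond. The amine is turned into diazonium salt 9 and nitrogen is replaced by hydrogen. The forward step must hand a hydrogen atom to the C3' radical faster than that radical can add to the phenyl ring of the neighbouring benzyl ether. A concentrated phosphorus–hydrogen donor is therefore planned rather than a solvent as hydrogen source.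

**8 from 6 (through 7).** All three C–Br bonds of ring B (C4', C5', C6') are cut in one operation. This is the place to cut because amine 6 has exactly three open carbons on ring B: two are ortho and para to nitrogen, and the third is para to the benzyloxy oxygen. Exhaustive substitution can therefore give only one product on that ring. The gain is that the carbon the C2' oxygen would otherwise hand to bromine is held by nitrogen. The forward reaction has to spare ring A and the benzyl group.

**6 from 5.** The amine is traced back to a nitro group. The reduction must leave two aryl bromides and the benzyl ether alone, which points to a metal reduction and away from hydrogenation.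

**5 from 3 and 4.** The bond between the bridging oxygen and C1 of ring A is cut. Cutting on this side lets ring A arrive with both bromines and the methoxy group already in place in boronic acid 4. It also makes ring B the nucleophile, as phenol 3, at a stage where its oxygen has only one ortho substituent. The other cut, oxygen to C1', would need a leaving group meta to the nitro group, which is not activated. A copper-mediated oxidative coupling at room temperature does not touch aryl bromides.

**3 from 1 and 2.** The benzyl–oxygen bond is cut. The two hydroxyls of 3-nitrocatechol 1 differ in acidity, the one beside the nitro group being the more acidic. One equivalent of a weak base and benzyl bromide 2 should therefore place the benzyl group on the oxygen that becomes C2'–O and leave the other free for the coupling.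

## Alternatives that were turned down

**Alternative 1:** Ring B is opened at C1'–C6' and C3'–C4'. 3,5-Dibromo-2-methoxyphenol A4 would be O-alkylated with a haloacetone to give the aryloxyacetone A2. In aqueous alkali the two α-carbons of A2 would condense with the two formyl groups of sodium nitromalonaldehyde A3 and, after double dehydration, close ring B as the nitrophenol A1.
- For it: the oxygen pattern of ring B is unambiguous, C3' carries hydrogen from the start (it is the former ketone methyl), the nitro group at C5' is a handle for the middle bromine, and the diaryl ether oxygen is attached by a simple alkylation instead of an aryl coupling.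
- Against it: A3 is an impact-sensitive salt that has to be prepared, A4 is not a standard catalogue phenol, and the condensation of an unsymmetrical, base-sensitive α-aryloxy ketone is not a dependable ring synthesis. After A1 the route still needs protection of the hydroxyl (which otherwise sends bromine to C3'), reduction, dibromination at C4' and C6', a Sandmeyer bromination at C5' and deprotection.
- Comparison: it is stronger on the certainty that C3' stays unsubstituted and on the ease of the ether bond. The chosen strategy offers a shorter sequence from catalogue compounds, no hazardous reagent, and all three bromines of ring B in one operation.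

**Alternative 2:** Ring A is carried as a cyclohexenone. The enone A6 would be made from the ring B phenol A7 and a 2-functionalised cyclohexanone unit. Bromination would then act alpha to the ketone, the acid set free would be lost, the ring would tautomerise to a phenol, and two further bromines would enter ortho and para to the new hydroxyl to give A5. O-Methylation and debenzylation would follow.
- For it: the two bromines of ring A land where a phenol hydroxyl sends them, and the ether bond is not made by coupling two arenes.
- Against it: the alternative presupposes A7, whose 2,3,4-tribromo pattern next to an unsubstituted carbon is exactly the difficult part of the target and is left unsolved. The phenoxide of A7 is hindered and weakly nucleophilic, the benzyl ether is exposed to acid during aromatisation, and a methylation step is added.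
- Comparison: it is as good or better on the regiochemistry of ring A, but in the chosen route that pattern is simply purchased in 4. The chosen strategy puts its key step on the problem that actually has to be solved, ring B.

**Alternative 3:** Ring A comes from an aryne. Fluoride would release the aryne from the silylaryl triflate A9, the caesium phenoxide of A7 would add at the aryne carbon remote from the flanking bromine, and the aryl anion so formed would attack the methoxy oxygen of the peroxide A10. The product A8 is identical with 10 and would need only the final debenzylation.
- For it: it is the most convergent plan, forming both C–O bonds of ring A in one operation, and the polarisation of the aryne by the adjacent bromine favours the desired regiochemistry.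
- Against it: it again needs A7. The aryl anion is ortho to a bromine and can expel bromide to give a second aryne, or be protonated, before it meets the peroxide. Methoxylation of an aryne-derived anion by a dialkyl peroxide in a three-component mode has no close analogy, and A9 needs its own multistep preparation.
- Comparison: it is stronger on convergence. The chosen strategy uses only established reaction types and builds the ring B pattern instead of assuming it.

Key step: step 4

## Route

Step 1
Reactants: 1 3-nitrocatechol; 2 benzyl bromide
Product: 3 2-(benzyloxy)-3-nitrophenol
Conditions: KHCO3 (1.1 equiv), DMF, 50 °C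
Reagents that add atoms: none
Why: Williamson ether synthesis under acidity control: the hydroxyl beside the nitro group is the more acidic, so one equivalent of hydrogencarbonate forms essentially only that phenoxide, which is benzylated, while the second hydroxyl stays protonated and free for step 2.

Step 2
Reactants: 3 2-(benzyloxy)-3-nitrophenol; 4 (3,5-dibromo-2-methoxyphenyl)boronic acid (2 equiv)
Product: 5 2-(benzyloxy)-1-(3,5-dibromo-2-methoxyphenoxy)-3-nitrobenzene
Conditions: Cu(OAc)2 (1.0 equiv), pyridine (5 equiv), 4 Å MS, CH2Cl2, O2 (balloon), rt
Reagents that add atoms: none
Why: Chan–Lam coupling: the phenoxide binds divalent copper, the aryl group is transferred from boron, and C–O reductive elimination from trivalent copper gives the diaryl ether, with O2 returning copper to the divalent state. The reaction runs at room temperature, leaves the aryl bromides, nitro group and benzyl ether untouched, and the phenol has only one ortho substituent at this stage.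

Step 3
Reactants: 5 2-(benzyloxy)-1-(3,5-dibromo-2-methoxyphenoxy)-3-nitrobenzene
Product: 6 2-(benzyloxy)-3-(3,5-dibromo-2-methoxyphenoxy)aniline
Conditions: Fe powder, NH4Cl, EtOH/H2O (4:1), 80 °C
Reagents that add atoms: none
Why: Béchamp-type reduction of the nitro group by iron in buffered aqueous ethanol; electron transfer from the metal does not cleave aryl bromides or the benzyl ether, as catalytic hydrogenation would.

Step 4
Reactants: 6 2-(benzyloxy)-3-(3,5-dibromo-2-methoxyphenoxy)aniline
Product: 8 2-(benzyloxy)-4,5,6-tribromo-3-(3,5-dibromo-2-methoxyphenoxy)aniline, via 4,6-dibromoaniline 7 (not isolated)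
Conditions: Br2 (3.1 equiv), NaOAc (4 equiv), AcOH/CH2Cl2, 0 °C to 40 °C, dark
Reagents that add atoms: bromine, BrBr
Why: Threefold electrophilic aromatic substitution through arenium ions. The free amino group at C3' stabilises the cations from attack at C6' (para) and C4' (ortho), so the first two equivalents should give dibromide 7 quickly at 0 °C. In 7 the only open carbon of ring B is C5', para to the benzyloxy oxygen at C2'; that oxygen stabilises the third arenium ion, and gentle warming should complete substitution between the two bromines, as in the exhaustive bromination of anilines and of catechol monoethers, the closest known reaction type. No ring is closed and no stereocentre is formed. The step needs selectivity between the rings: ring B carries NH2 and two oxygen donors, whereas ring A already bears two bromines, has no NH2 or OH, and holds its methoxy group twisted between two ortho neighbours, and the benzyl phenyl ring is only an alkylbenzene. Sodium acetate takes up the acid formed, so the amine is not protonated (which would reverse the reactivity order of the rings) and the benzyl ether sees no strong acid; darkness suppresses benzylic bromination. Because every open carbon of ring B ends up brominated, no regioisomer can form on that ring, and the charge of about three equivalents sets the stopping point.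

Step 5
Reactants: 8 2-(benzyloxy)-4,5,6-tribromo-3-(3,5-dibromo-2-methoxyphenoxy)aniline
Product: 10 1-(benzyloxy)-3,4,5-tribromo-2-(3,5-dibromo-2-methoxyphenoxy)benzene, via diazonium tetrafluoroborate 9 (not isolated)
Conditions: NOBF4 (1.2 equiv), MeCN, −30 °C to 0 °C; then 50% aq. H3PO2 (15 equiv), Cu2O (cat.), 0 °C to rt
Reagents that add atoms: none
Why: Diazotisation of the weakly basic, hindered aniline by the nitrosonium salt, then hydrodediazoniation by hypophosphorous acid, a Cu2O-initiated radical chain in which the aryl radical takes hydrogen from a P–H bond. A concentrated, fast hydrogen donor is chosen because the C3' radical stands ortho to the benzyloxy group and must be quenched before it can add to the benzyl phenyl ring; the aryl bromides and both ethers are inert.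

Step 6
Reactants: 10 1-(benzyloxy)-3,4,5-tribromo-2-(3,5-dibromo-2-methoxyphenoxy)benzene
Product: 11 3,4,5-tribromo-2-(3,5-dibromo-2-methoxyphenoxy)phenol
Conditions: BCl3 (1 M in CH2Cl2, 2.5 equiv), pentamethylbenzene (3 equiv), CH2Cl2, −78 °C; then H2O
Reagents that add atoms: none
Why: Lewis-acid cleavage of the aryl benzyl ether: BCl3 coordinates the ether oxygen and the benzyl cation is captured by pentamethylbenzene in a Friedel–Crafts alkylation. At −78 °C the aryl methyl ether and the diaryl ether should not be cleaved, and no reducing conditions touch the five bromines.

## Compound list

1 | 3-nitrocatechol (3-nitrobenzene-1,2-diol) | Oc1cccc([N+](=O)[O-])c1O | starting material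
2 | benzyl bromide | BrCc1ccccc1 | starting material
3 | 2-(benzyloxy)-3-nitrophenol | Oc1cccc([N+](=O)[O-])c1OCc1ccccc1 | intermediate
4 | (3,5-dibromo-2-methoxyphenyl)boronic acid | COc1c(Br)cc(Br)cc1B(O)O | starting material
5 | 2-(benzyloxy)-1-(3,5-dibromo-2-methoxyphenoxy)-3-nitrobenzene | COc1c(Br)cc(Br)cc1Oc1cccc([N+](=O)[O-])c1OCc1ccccc1 | intermediate
6 | 2-(benzyloxy)-3-(3,5-dibromo-2-methoxyphenoxy)aniline | COc1c(Br)cc(Br)cc1Oc1cccc(N)c1OCc1ccccc1 | intermediate
7 | 2-(benzyloxy)-4,6-dibromo-3-(3,5-dibromo-2-methoxyphenoxy)aniline | COc1c(Br)cc(Br)cc1Oc1c(Br)cc(Br)c(N)c1OCc1ccccc1 | intermediate (not isolated)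
8 | 2-(benzyloxy)-4,5,6-tribromo-3-(3,5-dibromo-2-methoxyphenoxy)aniline | COc1c(Br)cc(Br)cc1Oc1c(Br)c(Br)c(Br)c(N)c1OCc1ccccc1 | intermediate
9 | 2-(benzyloxy)-4,5,6-tribromo-3-(3,5-dibromo-2-methoxyphenoxy)benzenediazonium tetrafluoroborate | COc1c(Br)cc(Br)cc1Oc1c(Br)c(Br)c(Br)c([N+]#N)c1OCc1ccccc1.F[B-](F)(F)F | intermediate (not isolated)
10 | 1-(benzyloxy)-3,4,5-tribromo-2-(3,5-dibromo-2-methoxyphenoxy)benzene | COc1c(Br)cc(Br)cc1Oc1c(OCc2ccccc2)cc(Br)c(Br)c1Br | intermediate
11 | 3,4,5-tribromo-2-(3,5-dibromo-2-methoxyphenoxy)phenol | COc1c(Br)cc(Br)cc1Oc1c(O)cc(Br)c(Br)c1Br | target

## Step count and risks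

Total: 6 steps. Longest linear sequence: 6 steps, from 1 to 11; 2 and 4 are purchased.

**Step 4 (key step).** The third substitution, at C5' between two bromines and meta to nitrogen, may be slower than bromination of ring A at the carbons ortho or para to the bridging oxygen. It may also be slower than oxidation or ipso attack on the fully substituted aniline, especially if the amine is protonated or N-brominated.
Fallback: the C5' bromine would be installed before any ether or amine is present, setting out from 1 and coming back at 8.
- 1 would be monobrominated (Br2, 1 equiv, AcOH, rt) at the only carbon that is para to a hydroxyl and meta to the nitro group, to give 5-bromo-3-nitrobenzene-1,2-diol F1.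
- Benzylation with 2 as in step 1 would give 2-(benzyloxy)-5-bromo-3-nitrophenol F2.
- Coupling with 4 as in step 2 would give 2-(benzyloxy)-5-bromo-1-(3,5-dibromo-2-methoxyphenoxy)-3-nitrobenzene F3.
- Iron reduction as in step 3 would give 2-(benzyloxy)-5-bromo-3-(3,5-dibromo-2-methoxyphenoxy)aniline F4.
- F4 then needs only two bromines, ortho and para to nitrogen (NBS, 2 equiv, DMF, 0 °C), which should give 8.

**Step 5.** The aryl radical at C3' may add to the phenyl ring of the ortho benzyloxy group (a Pschorr-type six-membered ring closure) before hydrogen transfer. The ortho-benzyloxy diazonium salt may also lose its benzyl group on standing.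
Fallback: sets out from 8 and comes back at 10. Diazonium salt 9, generated as in step 5, would be treated with KI in aqueous MeCN at 0 °C to give 1-(benzyloxy)-3,4,5-tribromo-2-(3,5-dibromo-2-methoxyphenoxy)-6-iodobenzene F7; iodine transfer to the aryl radical should be faster than ring closure. Iodine–magnesium exchange with iPrMgCl·LiCl (THF, −40 °C), which is selective for iodine over bromine, and a quench with dilute HCl would then place hydrogen on C3' by a polar path.

**Step 2.** With an ortho substituent on each partner, transfer of the aryl group to copper may be slow, so that protodeboronation and oxidative homocoupling consume the boronic acid.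
Fallback: sets out from 4 and 3 and comes back at 5.
- Iododeboronation of 4 (NIS, MeCN, rt) would give 1,5-dibromo-3-iodo-2-methoxybenzene F5.
- Oxidation to trivalent iodine (mCPBA, TsOH·H2O, MeCN, 77 °C) and capture by 1,3,5-trimethoxybenzene would give (3,5-dibromo-2-methoxyphenyl)(2,4,6-trimethoxyphenyl)iodonium 4-methylbenzenesulfonate F6.
- The potassium phenoxide of 3 (t-BuOK, THF, rt) would be arylated by F6 without metal; ligand coupling at iodine transfers the more electron-poor aryl group and leaves the trimethoxyphenyl group on iodine.

**Step 1.** Alkylation may occur at the wrong oxygen or at both oxygens if the monoanion equilibrates or a second deprotonation takes place.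
Fallback: sets out from 2 and a purchased phenol with a single hydroxyl, 2-bromo-6-nitrophenol F8, and comes back at 3.
- Benzylation of F8 with 2 (K2CO3, DMF, 60 °C) would give 2-(benzyloxy)-1-bromo-3-nitrobenzene F9.
- Miyaura borylation (B2pin2, Pd(dppf)Cl2, KOAc, dioxane, 90 °C) would give 2-[2-(benzyloxy)-3-nitrophenyl]-4,4,5,5-tetramethyl-1,3,2-dioxaborolane F10.
- Oxidation of the C–B bond (H2O2, NaOH, THF, 0 °C) would give 3.

## Further compounds

F1 | step 4 | 5-bromo-3-nitrobenzene-1,2-diol | Oc1cc(Br)cc([N+](=O)[O-])c1O
F2 | step 4 | 2-(benzyloxy)-5-bromo-3-nitrophenol | Oc1cc(Br)cc([N+](=O)[O-])c1OCc1ccccc1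
F3 | step 4 | 2-(benzyloxy)-5-bromo-1-(3,5-dibromo-2-methoxyphenoxy)-3-nitrobenzene | COc1c(Br)cc(Br)cc1Oc1cc(Br)cc([N+](=O)[O-])c1OCc1ccccc1
F4 | step 4 | 2-(benzyloxy)-5-bromo-3-(3,5-dibromo-2-methoxyphenoxy)aniline | COc1c(Br)cc(Br)cc1Oc1cc(Br)cc(N)c1OCc1ccccc1
F5 | step 2 | 1,5-dibromo-3-iodo-2-methoxybenzene | COc1c(Br)cc(Br)cc1I
F6 | step 2 | (3,5-dibromo-2-methoxyphenyl)(2,4,6-trimethoxyphenyl)iodonium 4-methylbenzenesulfonate | COc1cc(OC)c([I+]c2cc(Br)cc(Br)c2OC)c(OC)c1.Cc1ccc(S(=O)(=O)[O-])cc1
F7 | step 5 | 1-(benzyloxy)-3,4,5-tribromo-2-(3,5-dibromo-2-methoxyphenoxy)-6-iodobenzene | COc1c(Br)cc(Br)cc1Oc1c(Br)c(Br)c(Br)c(I)c1OCc1ccccc1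
F8 | step 1 | 2-bromo-6-nitrophenol | Oc1c(Br)cccc1[N+](=O)[O-]
F9 | step 1 | 2-(benzyloxy)-1-bromo-3-nitrobenzene | Brc1cccc([N+](=O)[O-])c1OCc1ccccc1
F10 | step 1 | 2-[2-(benzyloxy)-3-nitrophenyl]-4,4,5,5-tetramethyl-1,3,2-dioxaborolane | CC1(C)OB(OC1(C)C)c1cccc([N+](=O)[O-])c1OCc1ccccc1
A1 | alternative 1 | 2-(3,5-dibromo-2-methoxyphenoxy)-4-nitrophenol | COc1c(Br)cc(Br)cc1Oc1cc([N+](=O)[O-])ccc1O
A2 | alternative 1 | 1-(3,5-dibromo-2-methoxyphenoxy)propan-2-one | COc1c(Br)cc(Br)cc1OCC(C)=O
A3 | alternative 1 | sodium nitromalonaldehyde | [Na+].O=C[C-](C=O)[N+](=O)[O-]
A4 | alternative 1 | 3,5-dibromo-2-methoxyphenol | COc1c(Br)cc(Br)cc1O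
A5 | alternative 2 | 2-[6-(benzyloxy)-2,3,4-tribromophenoxy]-4,6-dibromophenol | Oc1c(Br)cc(Br)cc1Oc1c(OCc2ccccc2)cc(Br)c(Br)c1Br
A6 | alternative 2 | 2-[6-(benzyloxy)-2,3,4-tribromophenoxy]cyclohex-2-en-1-one | O=C1CCCC=C1Oc1c(OCc2ccccc2)cc(Br)c(Br)c1Br
A7 | alternative 2 | 6-(benzyloxy)-2,3,4-tribromophenol | Oc1c(OCc2ccccc2)cc(Br)c(Br)c1Br
A8 | alternative 3 | 1-(benzyloxy)-3,4,5-tribromo-2-(3,5-dibromo-2-methoxyphenoxy)benzene | COc1c(Br)cc(Br)cc1Oc1c(OCc2ccccc2)cc(Br)c(Br)c1Br
A9 | alternative 3 | 2,4-dibromo-6-(trimethylsilyl)phenyl trifluoromethanesulfonate | C[Si](C)(C)c1cc(Br)cc(Br)c1OS(=O)(=O)C(F)(F)F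
A10 | alternative 3 | tert-butyl methyl peroxide | COOC(C)(C)C
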